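**Retrosynthetic overview**
- The target is the all-trans (2R,3S,4S,5R) isomer. It comes from global desilylation of a tetrahydrofuran. The benzylic C–O ring bond of that tetrahydrofuran is made last, by SN1 cycloetherification of a 1,4-diaryl-1,4-diol with both CH2OH groups masked.
- The diol comes from hydride opening of an unsymmetrical exo,exo-4,8-diaryl-3,7-dioxabicyclo[3.3.0]octane-2,6-dione, which already holds all four stereocentres.
- The bislactone comes from a one-flask sequential double Evans syn-aldol. The bis(boron enolate) of N,N′-succinylbis[(R)-4-benzyloxazolidinone] reacts with two different aryl aldehydes, then lactonises twice with loss of both auxiliaries. This makes C7–C8, C7′–C8′ and two C–O bonds.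
- Ring order: both γ-lactone rings form together, both are opened reductively, then the tetrahydrofuran ring is closed.

Assumption: reagent additions in one flask without work-up in between count as one step. Lignan numbering is used in the comments (C7/C7′ benzylic, C8/C8′, C9/C9′).

**Step 1**
Reactants: 1 (R)-4-benzyl-1,3-oxazolidin-2-one (2 equiv); 2 succinyl chloride
Product: 4 1,4-bis[(4R)-4-benzyl-2-oxo-1,3-oxazolidin-3-yl]butane-1,4-dione, via N-lithio oxazolidinone 3 (not isolated)
Conditions: n-BuLi (2.05 equiv), THF, −78 °C; then 2 (1.0 equiv), −78 → 0 °C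
Reagents that add atoms: none
Why: This is a twofold N-acylation of the lithiated oxazolidinone (Evans imide formation) at both acid chloride termini, and the auxiliary stereocentre is not touched.

**Step 2**
Reactants: 5 syringaldehyde
Product: 6 4-(tert-butyldimethylsilyloxy)-3,5-dimethoxybenzaldehyde
Conditions: TBSCl, imidazole, DMF, rt
Reagents that add atoms: tert-butyldimethylsilyl chloride, CC(C)(C)[Si](C)(C)Cl
Why: Silyl ether protection masks the acidic phenol, which would otherwise quench the boron enolate and make the later bislactone prone to quinone-methide fragmentation; no stereocentre is involved.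

**Step 3 (key step)**
Reactants: 4 bis-imide; 6 silylated syringaldehyde (1.0 equiv, added first); 7 3,4,5-trimethoxybenzaldehyde (2.0 equiv, added second)
Product: 11 (1R,4R,5R,8R)-4-[4-(tert-butyldimethylsilyloxy)-3,5-dimethoxyphenyl]-8-(3,4,5-trimethoxyphenyl)-3,7-dioxabicyclo[3.3.0]octane-2,6-dione, via bis-boron dienolate 8 (not isolated), via mono-aldolate enolate 9 (not isolated), via bis-hydroxy bis-imide 10 (not isolated)
Conditions: Bu2BOTf (2.3 equiv), i-Pr2NEt (2.6 equiv), CH2Cl2, 0 °C; 6, −78 → −40 °C; 7, −40 → 0 °C; pH 7 buffer, MeOH, 30% H2O2, 0 °C → rt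
Reagents that add atoms: none
Why: Proposed new method: soft double enolisation gives the conjugated (Z,Z)-bis(boron enolate) 8, and each terminus reacts through an Evans Zimmerman–Traxler chair on the face away from the benzyl group of its own (R)-auxiliary, giving 7R,8R and 7′R,8′R (syn,syn with the C2-type 8,8′ relationship); the first aldol is faster than the second because it turns an unhindered dienolate terminus into an α-branched enolate, so one equivalent of 6 is taken up once before 7 is added; the still-enolised second imide cannot be attacked by the first aldolate, and after boron removal each γ-hydroxy imide expels its oxazolidinone, closing both lactones of the exo,exo cis-fused bicycle in the same operation; the closest known reaction types are the Evans syn-aldol/lactonisation of succinate-derived N-acyloxazolidinones to paraconic-type lactones and the racemic double aldol–bislactonisation of succinate dianions or 2,5-bis(silyloxy)furans with aryl aldehydes.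

**Step 4**
Reactants: 11 bislactone
Product: 12 (1R,2S,3S,4R)-1-[4-(tert-butyldimethylsilyloxy)-3,5-dimethoxyphenyl]-2,3-bis(hydroxymethyl)-4-(3,4,5-trimethoxyphenyl)butane-1,4-diol
Conditions: LiBH4 (4 equiv), MeOH (4 equiv), THF, 0 °C → rt
Reagents that add atoms: none
Why: Hydride reduction of both lactones cleaves only the acyl–O bonds, so both benzylic carbinols keep their configuration and C9/C9′ become CH2OH; the cis-fused bicycle cannot epimerise at C8/C8′ before it is reduced, and the aryl silyl ether is inert to LiBH4.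

**Step 5**
Reactants: 12 tetraol
Product: 15 (2R,3S,4S,5R)-2-[4-(tert-butyldimethylsilyloxy)-3,5-dimethoxyphenyl]-3,4-bis[(tert-butyldimethylsilyloxy)methyl]-5-(3,4,5-trimethoxyphenyl)tetrahydrofuran, via trisilyl 1,4-diol 13 (not isolated), via benzylic mesylate 14 (not isolated)
Conditions: TBSCl (2.1 equiv), Et3N, DMAP (cat.), CH2Cl2, 0 °C → rt; then MsCl (1.2 equiv), Et3N, −20 °C → rt
Reagents that add atoms: tert-butyldimethylsilyl chloride, CC(C)(C)[Si](C)(C)Cl
Why: Primary-selective silylation removes the two CH2OH oxygens as competing nucleophiles (they would give the furofuran); mesylation of either benzylic carbinol (14 is drawn at the trimethoxyphenyl carbinol, and the other regioisomer converges on the same product) then gives an electron-rich sulfonate that ionises and is captured 5-exo by the other carbinol oxygen (SN1 cycloetherification), with the aryl group settling trans to the neighbouring CH2OTBS so that the R configuration re-forms, while the Et3N medium prevents re-ionisation and Friedel–Crafts closure to an aryltetralin.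

**Step 6**
Reactants: 15 trisilylated tetrahydrofuran
Product: 16 4-[(2R,3S,4S,5R)-3,4-bis(hydroxymethyl)-5-(3,4,5-trimethoxyphenyl)tetrahydrofuran-2-yl]-2,6-dimethoxyphenol (target)
Conditions: TBAF (3.5 equiv), AcOH (3.5 equiv), THF, 0 °C → rt
Reagents that add atoms: none
Why: Fluoride-mediated global desilylation under acetic acid buffering keeps the phenol protonated, so the ring does not open through a quinone methide, and avoids any acid strong enough to rearrange the diol to the furofuran; no stereocentre is touched.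

**Compound list**
1 | (R)-4-benzyl-1,3-oxazolidin-2-one | O=C1N[C@H](Cc2ccccc2)CO1 | starting material
2 | succinyl chloride | O=C(Cl)CCC(=O)Cl | starting material
3 | lithium (R)-4-benzyl-2-oxo-1,3-oxazolidin-3-ide | [Li]N1[C@H](Cc2ccccc2)COC1=O | intermediate
4 | 1,4-bis[(4R)-4-benzyl-2-oxo-1,3-oxazolidin-3-yl]butane-1,4-dione | O=C(CCC(=O)N1[C@H](Cc2ccccc2)COC1=O)N1[C@H](Cc2ccccc2)COC1=O | intermediate
5 | syringaldehyde | COc1cc(C=O)cc(OC)c1O | starting material
6 | 4-(tert-butyldimethylsilyloxy)-3,5-dimethoxybenzaldehyde | COc1cc(C=O)cc(OC)c1O[Si](C)(C)C(C)(C)C | intermediate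
7 | 3,4,5-trimethoxybenzaldehyde | COc1cc(C=O)cc(OC)c1OC | starting material
8 | (1Z,3Z)-1,4-bis(dibutylboryloxy)-1,4-bis[(4R)-4-benzyl-2-oxooxazolidin-3-yl]buta-1,3-diene | CCCCB(CCCC)O/C(=C\C=C(/OB(CCCC)CCCC)N1[C@H](Cc2ccccc2)COC1=O)N1[C@H](Cc2ccccc2)COC1=O | intermediate
9 | (7′R,8′R) mono boron aldolate of 6 that still carries the second (Z)-boron enolate | COc1cc(cc(OC)c1O[Si](C)(C)C(C)(C)C)[C@H](OB(CCCC)CCCC)[C@H](C(=O)N1[C@H](Cc2ccccc2)COC1=O)/C=C(\OB(CCCC)CCCC)N1[C@H](Cc2ccccc2)COC1=O | intermediate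
10 | (2R,3R)-2-[(R)-hydroxy(3,4,5-trimethoxyphenyl)methyl]-3-[(R)-[4-(TBSO)-3,5-dimethoxyphenyl](hydroxy)methyl]-1,4-bis[(4R)-4-benzyl-2-oxooxazolidin-3-yl]butane-1,4-dione | COc1cc(cc(OC)c1OC)[C@H](O)[C@H](C(=O)N1[C@H](Cc2ccccc2)COC1=O)[C@@H](C(=O)N1[C@H](Cc2ccccc2)COC1=O)[C@@H](O)c1cc(OC)c(O[Si](C)(C)C(C)(C)C)c(OC)c1 | intermediate
11 | (1R,4R,5R,8R)-4-[4-(TBSO)-3,5-dimethoxyphenyl]-8-(3,4,5-trimethoxyphenyl)-3,7-dioxabicyclo[3.3.0]octane-2,6-dione (cis-fused, both aryl groups exo) | O=C1O[C@@H](c3cc(OC)c(O[Si](C)(C)C(C)(C)C)c(OC)c3)[C@H]2[C@@H]1[C@H](c4cc(OC)c(OC)c(OC)c4)OC2=O | intermediate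
12 | (1R,2S,3S,4R)-1-[4-(TBSO)-3,5-dimethoxyphenyl]-2,3-bis(hydroxymethyl)-4-(3,4,5-trimethoxyphenyl)butane-1,4-diol | COc1cc(cc(OC)c1OC)[C@H](O)[C@H](CO)[C@@H](CO)[C@@H](O)c1cc(OC)c(O[Si](C)(C)C(C)(C)C)c(OC)c1 | intermediate
13 | 9,9′-bis-O-TBS ether of 12 (both benzylic OH free) | COc1cc(cc(OC)c1OC)[C@H](O)[C@H](CO[Si](C)(C)C(C)(C)C)[C@@H](CO[Si](C)(C)C(C)(C)C)[C@@H](O)c1cc(OC)c(O[Si](C)(C)C(C)(C)C)c(OC)c1 | intermediate
14 | mono-mesylate of 13 at the trimethoxyphenyl carbinol | COc1cc(cc(OC)c1OC)[C@H](OS(C)(=O)=O)[C@H](CO[Si](C)(C)C(C)(C)C)[C@@H](CO[Si](C)(C)C(C)(C)C)[C@@H](O)c1cc(OC)c(O[Si](C)(C)C(C)(C)C)c(OC)c1 | intermediate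
15 | (2R,3S,4S,5R)-2-[4-(TBSO)-3,5-dimethoxyphenyl]-3,4-bis[(TBSO)methyl]-5-(3,4,5-trimethoxyphenyl)tetrahydrofuran (all-trans) | COc1cc([C@@H]2O[C@@H](c3cc(OC)c(OC)c(OC)c3)[C@H](CO[Si](C)(C)C(C)(C)C)[C@H]2CO[Si](C)(C)C(C)(C)C)cc(OC)c1O[Si](C)(C)C(C)(C)C | intermediate
16 | 4-[(2R,3S,4S,5R)-3,4-bis(hydroxymethyl)-5-(3,4,5-trimethoxyphenyl)tetrahydrofuran-2-yl]-2,6-dimethoxyphenol | COc1cc([C@@H]2O[C@@H](c3cc(OC)c(OC)c(OC)c3)[C@H](CO)[C@H]2CO)cc(OC)c1O | target

**Totals**
Total step count: 6. Longest linear sequence: 5 (1 → 4 → 11 → 12 → 15 → 16, or equally 5 → 6 → 11 → 12 → 15 → 16).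

**Steps most likely to fail**

Step 3 carries the most risk. The hindered second aldol may stall, or the two aldehydes may not be taken up one after the other, which would leave a statistical mixture of bislactones. The fallback gives up differentiation in the key step and desymmetrises at the very end. It sets out from 4 and 6. Bis-enolate 8 is treated with 6 alone (2.5 equiv), which gives the C2-symmetric bis-hydroxy bis-imide F1. This lactonises to the C2-symmetric bislactone F2. LiBH4 gives the symmetric tetraol F3. TBSCl/Et3N/DMAP gives the tetrasilyl 1,4-diol F4. MsCl/Et3N takes this through the benzylic mesylate F5 to the all-trans tetrasilyl tetrahydrofuran F6. TBAF/AcOH then releases the C2-symmetric bisphenol diol F7. The two phenols of F7 are homotopic, so MeI (1.0 equiv) with K2CO3 in acetone can give only one monomethyl ether. The conversion is statistical, and F7 is recovered and recycled. This fallback rejoins the route at 16.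

Step 5 is the second risk. Silylation may not be selective enough, or the closure may be partly SN2-like and give a 2,3-cis epimer, or a benzylic chloride may build up. The fallback closes the ring through a site-selective quinone methide instead of a sulfonate. It sets out from 13, which is isolated this time. Cs2CO3 (0.5 equiv) in DMF–H2O cleaves only the aryl silyl ether and gives the free-phenol diol F8. Diphenyl phosphate (10 mol %) with 4 Å molecular sieves in CH2Cl2 dehydrates only the p-hydroxybenzylic carbinol, giving the p-quinone methide F9. The untouched trimethoxyphenyl carbinol then adds to F9 in a reversible 5-exo oxa-1,6-addition. This settles on the all-trans phenolic bis-silyl tetrahydrofuran F10. TBAF/AcOH then rejoins the route at 16.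

Step 1 is the third risk. Succinyl chloride can react through cyclic or ketene-type forms, giving mono-acylated and ring-closed by-products. The fallback installs the two auxiliaries one after the other from the anhydride. It sets out from 1. The lithio salt 3 opens succinic anhydride to the imide acid F11. PivCl/Et3N turns F11 into the mixed pivalic anhydride F12. A second equivalent of 1 with LiCl and Et3N acylates on F12, which rejoins the route at 4.

**Further compounds**
F1 | step 3 | C2-symmetric (2R,3R)-2,3-bis[(R)-[4-(TBSO)-3,5-dimethoxyphenyl](hydroxy)methyl]-1,4-bis[(4R)-4-benzyl-2-oxooxazolidin-3-yl]butane-1,4-dione | COc1cc(cc(OC)c1O[Si](C)(C)C(C)(C)C)[C@H](O)[C@H](C(=O)N1[C@H](Cc2ccccc2)COC1=O)[C@@H](C(=O)N1[C@H](Cc2ccccc2)COC1=O)[C@@H](O)c1cc(OC)c(O[Si](C)(C)C(C)(C)C)c(OC)c1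
F2 | step 3 | (1R,4R,5R,8R)-4,8-bis[4-(TBSO)-3,5-dimethoxyphenyl]-3,7-dioxabicyclo[3.3.0]octane-2,6-dione | O=C1O[C@@H](c3cc(OC)c(O[Si](C)(C)C(C)(C)C)c(OC)c3)[C@H]2[C@@H]1[C@H](c4cc(OC)c(O[Si](C)(C)C(C)(C)C)c(OC)c4)OC2=O
F3 | step 3 | (1R,2S,3S,4R)-1,4-bis[4-(TBSO)-3,5-dimethoxyphenyl]-2,3-bis(hydroxymethyl)butane-1,4-diol | COc1cc(cc(OC)c1O[Si](C)(C)C(C)(C)C)[C@H](O)[C@H](CO)[C@@H](CO)[C@@H](O)c1cc(OC)c(O[Si](C)(C)C(C)(C)C)c(OC)c1
F4 | step 3 | 9,9′-bis-O-TBS ether of F3 | COc1cc(cc(OC)c1O[Si](C)(C)C(C)(C)C)[C@H](O)[C@H](CO[Si](C)(C)C(C)(C)C)[C@@H](CO[Si](C)(C)C(C)(C)C)[C@@H](O)c1cc(OC)c(O[Si](C)(C)C(C)(C)C)c(OC)c1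
F5 | step 3 | mono-mesylate of F4 | COc1cc(cc(OC)c1O[Si](C)(C)C(C)(C)C)[C@H](OS(C)(=O)=O)[C@H](CO[Si](C)(C)C(C)(C)C)[C@@H](CO[Si](C)(C)C(C)(C)C)[C@@H](O)c1cc(OC)c(O[Si](C)(C)C(C)(C)C)c(OC)c1
F6 | step 3 | (2R,3S,4S,5R)-2,5-bis[4-(TBSO)-3,5-dimethoxyphenyl]-3,4-bis[(TBSO)methyl]tetrahydrofuran | COc1cc([C@@H]2O[C@@H](c3cc(OC)c(O[Si](C)(C)C(C)(C)C)c(OC)c3)[C@H](CO[Si](C)(C)C(C)(C)C)[C@H]2CO[Si](C)(C)C(C)(C)C)cc(OC)c1O[Si](C)(C)C(C)(C)C
F7 | step 3 | (2R,3S,4S,5R)-2,5-bis(4-hydroxy-3,5-dimethoxyphenyl)-3,4-bis(hydroxymethyl)tetrahydrofuran | COc1cc([C@@H]2O[C@@H](c3cc(OC)c(O)c(OC)c3)[C@H](CO)[C@H]2CO)cc(OC)c1O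
F8 | step 5 | free-phenol analogue of 13 (9,9′-bis-O-TBS, both benzylic OH free) | COc1cc(cc(OC)c1OC)[C@H](O)[C@H](CO[Si](C)(C)C(C)(C)C)[C@@H](CO[Si](C)(C)C(C)(C)C)[C@@H](O)c1cc(OC)c(O)c(OC)c1
F9 | step 5 | 2,6-dimethoxy-p-quinone methide derived from F8 | COc1cc(cc(OC)c1OC)[C@H](O)[C@H](CO[Si](C)(C)C(C)(C)C)[C@@H](CO[Si](C)(C)C(C)(C)C)C=C1C=C(OC)C(=O)C(OC)=C1
F10 | step 5 | 4-[(2R,3S,4S,5R)-3,4-bis[(TBSO)methyl]-5-(3,4,5-trimethoxyphenyl)tetrahydrofuran-2-yl]-2,6-dimethoxyphenol | COc1cc([C@@H]2O[C@@H](c3cc(OC)c(OC)c(OC)c3)[C@H](CO[Si](C)(C)C(C)(C)C)[C@H]2CO[Si](C)(C)C(C)(C)C)cc(OC)c1O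
F11 | step 1 | 4-[(4R)-4-benzyl-2-oxo-1,3-oxazolidin-3-yl]-4-oxobutanoic acid | O=C(O)CCC(=O)N1[C@H](Cc2ccccc2)COC1=O
F12 | step 1 | mixed pivalic anhydride of F11 | CC(C)(C)C(=O)OC(=O)CCC(=O)N1[C@H](Cc2ccccc2)COC1=O
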